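## Analysis of the target

Isodihydromaldoxin (22) is a diaryl ether: two benzene rings joined through one oxygen, with no fused ring and no stereocentre, and the ether axis, although it carries three ortho substituents, is expected to rotate freely, so nothing stereochemical has to be set. Ring A is a methyl benzoate with CO2CH3 at C1, the ether oxygen at C2, OCH3 at C3, OH at C5 and hydrogens at C4 and C6. Ring B is a salicylic acid with CO2H at C1, OH at C2, Cl at C3, CH3 at C4, H at C5 and the ether oxygen at C6. The sensitive groups are two carboxyl groups that must end at different levels (ester on ring A, free acid on ring B), two phenols on electron-rich rings that are easily oxidised or halogenated, and an aryl chloride that rules out hydrogenolytic deprotection. The first difficulty is the ether bond: its oxygen is flanked by CO2CH3 and OCH3 on ring A and by CO2H on ring B, and both rings are electron-rich, so joining two finished arenes is unattractive. The second is that ring B is pentasubstituted and its chlorine must sit at C3, between OH and CH3, not at the equally activated C5. The strategy rests on the pattern of ring B: a resorcinol (oxygens at C2 and C6) with a carbon substituent at C1 between the two oxygens, one oxygen free and the other arylated, and a contiguous C3(Cl)–C4(CH3)–C5(H) edge. A vinylketene (supplying C2, C5, C4 and C3) and an alkynyl ether (supplying C1 and C6) assemble exactly this pattern.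

## Retrosynthetic reasoning

**22 back to 20 (functional group changes only).** The ring A phenol of 22 is masked as its MOM ether (21), and the ring B carboxyl is taken back to the aldehyde 20. The two carboxyl groups therefore never sit at the same oxidation level: ring A carries its methyl ester from the start, and the ring B acid appears only by oxidation in the penultimate step, so no selective hydrolysis or esterification is needed. The MOM group stays on during the oxidation to protect ring A and is removed last.

**20 to 9 and 14 (key disconnection).** The aldehyde of 20 is traced to its diethyl acetal 19, which is formed and hydrolysed in one flask. The acetal is chosen over an ester because it does not conjugate with the alkyne of 9 and leaves it nucleophilic. Three bonds of ring B are then cut: C1–C2, C5–C6 and C2–C3. Ring B falls into a two-carbon piece (C1 and C6, the alkyne of 9) and a four-carbon piece (C2, C5, C4, C3, the chlorovinylketene 15 that 14 releases on heating). The cut is made here because the ether oxygen then stays attached to C6 as part of an alkyne, so the crowded oxygen–ring B bond is never formed on an arene. Chlorine and methyl arrive on the four-carbon piece, so no electrophilic chlorination of a resorcinol is needed and every ring B substituent is fixed by connectivity. The forward reaction has to open 14, add 9 to the ketene with the correct orientation, reopen the adduct, close the six-membered ring and tautomerise to the phenol 19.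

**9 to 8, and 8 to 5 and 7.** The bond between the ring A oxygen and the alkyne carbon is cut. A phenoxide cannot substitute at an sp carbon, so the alkyne is traced back to the bromoenol ether 8. In 8 the oxygen has replaced the bromine of 7 that lies trans to the acetal-bearing substituent; the forward steps are a copper-catalysed vinylation of 5 and an anti-elimination of HBr. Routes through a metalated alkynyl ether are excluded because the ring A ester would not survive an organolithium reagent.

**7 to 6.** The C=C bond of 7 is cut to the aldehyde 6, which already carries the acetal; the forward step is a dibromomethylenation.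

**5 to 4, 3 and 1.** The MOM ether of 5 is removed to the hydroquinone ester 4, the ester to the acid 3, and the C5–O bond of 3 is cut to 1. In 1 both positions ortho to the phenol are blocked, so a para-hydroxylation can only occur at C5. In 4 the two hydroxyl groups differ strongly: the one at C2 is hindered and hydrogen-bonded to the ester, so the C5 hydroxyl can be protected alone.

**14 to 13, and 13 to 10 and 11.** One chlorine is added back to 14 to give 13, whose four-membered ring is cut into propyne 10 and dichloroketene 12, the latter generated from 11. The forward [2+2] cycloaddition places the methyl group next to the CCl2 carbon, and a controlled reduction then removes one of the two chlorines.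

## Alternatives that were turned down

**Alternative 1: ring B from a 2-pyrone.** Ring B bonds C1–C2 and C3–C4 are cut. The pyrone A1 supplies C1, C6, C5 and C4 with the ether oxygen already at the pyrone 4-position, and the ketene acetal A2 supplies C2 and C3 with the chlorine. In the forward step an inverse-demand [4+2] cycloaddition is followed by extrusion of the lactone bridge and loss of one ethoxy group to give the benzene A3.

- For: the aryl–oxygen–carbon bond of A1 would come from an addition–elimination at the pyrone 4-position. That reaction is indifferent to ortho substituents on the phenoxide and needs neither copper nor a strong base, so on this point the alternative is stronger than the chosen route. The orientation of the cycloaddition (nucleophilic carbon of A2 to pyrone C6, acetal carbon to C3) follows the usual polarity, and the ring B carboxyl arrives at the acid level.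
- Against: the 4-aryloxy group donates into the pyrone and raises the energy of the diene that must accept electrons. The new C3–C4 bond joins the methyl-bearing pyrone carbon to the chlorine-bearing carbon of A2, which is hindered and inductively deactivated. A3 carries an O-ethyl group at ring B C2. Cleaving it with a Lewis acid risks the ring A methoxy, which sits next to the ether oxygen and is set up for chelation-assisted cleavage, and hydrogenolysis of the two benzyl groups must spare the aryl chloride.
- Comparison: the chosen route delivers the C2 hydroxyl free and needs only mild acid for deprotection. Its ring-forming step relies on a nucleophilic alkyne and an electrophilic ketene and does not require a deactivated diene to react.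

**Alternative 2: ring A by annulation of an aryloxypyruvate.** Ring A bonds C2–C3 and C6–C1 are cut. The pyruvate A4 carries the complete ring B and ring A atoms C1 and C2; the enone A5 supplies C3 to C6. In the forward step the enolate carbon of A4 displaces one methoxy group of A5, the acetyl methyl group then adds to the pyruvate ketone, and dehydration and tautomerisation give the phenol A6.

- For: the ether bond is made by simple alkylation of a ring B phenol, which is easier than the copper step of the chosen route. The ring A hydroxyl emerges free, and A6 is one acid treatment from the target, so the endgame is shorter than the chosen one.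
- Against: the ketone of A4 is highly electrophilic and its CH2 group is acidic, so self-condensation competes. The enolate of A4 also sits five atoms from the ring B ester carbonyl and can close a five-membered ring onto it. The acceptor carbon of A5 bears two donor methoxy groups and is a poor electrophile. Ring B, the more heavily substituted ring, must be made beforehand with its chlorine by substitution chemistry.
- Comparison: the annulation has no close counterpart among known reactions, whereas the ring formation of the chosen route belongs to an established reaction class. The chosen route is longer after the ring-forming step but does not need a finished pentasubstituted ring B.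

**Alternative 3: aryne, phenoxide and carbon dioxide.** The bonds O–C6 and C1–CO2H of ring B are cut and no ring is formed. Fluoride releases the aryne A8 from the silyl triflate A7, the phenoxide of 5 adds at C6, and the aryl anion at C1 is to be captured by carbon dioxide A9 to give the acid A10.

- For: this is the most convergent plan. The crowded ether forms at room temperature without a metal, the C2 alkoxy group directs the phenoxide to the distal aryne carbon, and A10 needs a single acid step. On step count after the union it is stronger than the chosen route.
- Against: the aryl anion at C1 is formed ortho to an aryloxy group whose ring carries an ester on the neighbouring carbon. Intramolecular acyl transfer through a six-membered transition state to the xanthone A11 should outrun intermolecular capture of A9. A9 also ties up the phenoxide as a carbonate. A7 is a hexasubstituted benzene that needs its own long synthesis, with the chlorine placed by electrophilic substitution.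
- Comparison: the chosen route has more steps after the union, but its ring-forming step has no built-in competing cyclisation, and it places the chlorine by connectivity.

Key step: step 9

Remark on the chemistry: 6 is taken to be available as the anhydrous monomer, and the ether axis of 22 is taken to rotate freely; 14, 16 and 18 are racemic.

## Route

Step 1
Reactants: 1 2-hydroxy-3-methoxybenzoic acid
Product: 3 2,5-dihydroxy-3-methoxybenzoic acid, via aryl sulfate 2 (not isolated)
Conditions: K2S2O8, NaOH, H2O, 0 °C → rt; then HCl (aq), 90 °C
Reagents that add atoms: potassium peroxodisulfate K2S2O8, [K+].[K+].[O-]S(=O)(=O)OOS(=O)(=O)[O-]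
Why: Elbs persulfate oxidation: the phenoxide of 1 is attacked by peroxodisulfate para to the phenolic oxygen, and hot acid hydrolyses the aryl sulfate 2 to the hydroquinone. Both ortho positions are blocked by CO2H and OCH3, so only C5 is open.

Step 2
Reactants: 3 2,5-dihydroxy-3-methoxybenzoic acid
Product: 4 methyl 2,5-dihydroxy-3-methoxybenzoate
Conditions: MeOH, H2SO4 (cat.), reflux, under N2
Reagents that add atoms: methanol, CO
Why: Fischer esterification of a salicylic acid in excess methanol; the hydroquinone is stable to acid when air is excluded.

Step 3
Reactants: 4 methyl 2,5-dihydroxy-3-methoxybenzoate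
Product: 5 methyl 2-hydroxy-3-methoxy-5-(methoxymethoxy)benzoate
Conditions: MOMCl (1.05 equiv), i-Pr2NEt, CH2Cl2, 0 °C
Reagents that add atoms: chloromethyl methyl ether, COCCl
Why: O-alkylation of a phenol: the C5 hydroxyl is free and unhindered, whereas the C2 hydroxyl is flanked by OCH3 and CO2CH3 and hydrogen-bonded to the ester carbonyl, so one equivalent of MOMCl should react at O5 only.

Step 4
Reactants: 6 2,2-diethoxyacetaldehyde
Product: 7 1,1-dibromo-3,3-diethoxyprop-1-ene
Conditions: CBr4, PPh3, Et3N, CH2Cl2, 0 °C
Reagents that add atoms: carbon tetrabromide, BrC(Br)(Br)Br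
Why: Ramirez dibromomethylenation (first stage of the Corey–Fuchs sequence) of an aldehyde; Et3N buffers the phosphorus bromide by-products so that the acid-labile acetal survives.

Step 5
Reactants: 5 methyl 2-hydroxy-3-methoxy-5-(methoxymethoxy)benzoate; 7 1,1-dibromo-3,3-diethoxyprop-1-ene
Product: 8 methyl 2-{[(1Z)-1-bromo-3,3-diethoxyprop-1-en-1-yl]oxy}-3-methoxy-5-(methoxymethoxy)benzoate
Conditions: CuI (10 mol %), 2,2'-bipyridine (20 mol %), K3PO4, 7 in 1.5-fold amount, PhMe, 110 °C
Reagents that add atoms: none
Why: Copper-catalysed Ullmann-type vinylation of a phenol with a 1,1-dibromoalkene: the copper phenoxide reacts at the less hindered C–Br bond, trans to the acetal-bearing substituent, so the remaining bromine is cis to CH(OEt)2 (Z) and anti to the vinylic hydrogen. The surplus of 7 suppresses a second substitution, and anhydrous K3PO4 in toluene leaves ester, MOM ether and acetal alone.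

Step 6
Reactants: 8 methyl 2-{[(1Z)-1-bromo-3,3-diethoxyprop-1-en-1-yl]oxy}-3-methoxy-5-(methoxymethoxy)benzoate
Product: 9 methyl 2-[(3,3-diethoxyprop-1-yn-1-yl)oxy]-3-methoxy-5-(methoxymethoxy)benzoate
Conditions: KN(SiMe3)2 (1.2 equiv), THF, −78 → −40 °C
Reagents that add atoms: none
Why: E2 anti-dehydrobromination of a bromoenol ether to the ynol ether. A silylamide at low temperature is used in place of an alkoxide because it cannot transesterify the methyl ester and is less likely to isomerise the propargylic acetal to an allene. The product is passed through base-washed silica and used at once, since ynol ethers hydrate under acid.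

Step 7
Reactants: 10 propyne; 11 trichloroacetyl chloride
Product: 13 4,4-dichloro-3-methylcyclobut-2-en-1-one, via dichloroketene 12 (not isolated)
Conditions: Zn(Cu) couple, condensed 10 in excess, Et2O/DME, 0 °C → rt
Reagents that add atoms: none
Why: Zinc dechlorinates 11 to dichloroketene 12, which adds to the alkyne in a [2+2] cycloaddition; the unsubstituted alkyne carbon bonds to the ketene carbonyl carbon, so the methyl group ends at C3 next to the CCl2 carbon. DME binds the ZnCl2 formed and keeps it from degrading the product.

Step 8
Reactants: 13 4,4-dichloro-3-methylcyclobut-2-en-1-one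
Product: 14 4-chloro-3-methylcyclobut-2-en-1-one (racemic)
Conditions: Zn (1.1 equiv), AcOH, TMEDA, EtOH, 0 °C
Reagents that add atoms: none
Why: Zinc reduction of an α,α-dichloroketone is stepwise, the first C–Cl bond of the geminal pair being reduced much more easily than the second, so a small excess of zinc at 0 °C in buffered AcOH should stop at the monochloride after protonation at C4. The volatile product is kept as a toluene solution.

Step 9
Reactants: 9 methyl 2-[(3,3-diethoxyprop-1-yn-1-yl)oxy]-3-methoxy-5-(methoxymethoxy)benzoate; 14 4-chloro-3-methylcyclobut-2-en-1-one
Product: 20 methyl 2-(4-chloro-2-formyl-3-hydroxy-5-methylphenoxy)-3-methoxy-5-(methoxymethoxy)benzoate, via chlorovinylketene 15 (not isolated), via 4-vinylcyclobutenone 16 (not isolated), via dienylketene 17 (not isolated), via cyclohexa-2,4-dienone 18 (not isolated), via acetal phenol 19 (not isolated)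
Conditions: PhMe, 80 °C (solution of 14 added over 2 h) then 110 °C, base-washed glass; then solvent removed, PPTS, acetone/H2O, rt
Reagents that add atoms: water, O
Why: Danheiser benzannulation: thermal conrotatory four-electron opening of 14 gives the chlorovinylketene 15, in which the chlorine, a lone-pair donor at C4, is expected to have rotated outward (E isomer). The ynol ether 9 adds to the ketene in a [2+2] cycloaddition in which its nucleophilic carbon, the acetal-bearing one remote from oxygen, bonds to the ketene carbonyl carbon (ring B C1–C2) and the oxygen-bearing carbon bonds to the ketene α-carbon (C6–C5), giving the 4-vinylcyclobutenone 16. A second, reversible four-electron opening converts 16 into the dienylketene 17 (only the isomer with the vinyl arm turned inward can cyclise and is drained off), which closes ring B by a thermal six-electron disrotatory electrocyclisation between the ketene carbon and the chlorine-bearing terminus (C2–C3) to the dienone 18, and a proton shift from C3 to oxygen gives the phenol 19. The closest known reaction type is the benzannulation of cyclobutenones with alkoxy- and silyloxyalkynes; an aryl alkynyl ether and a 4-chlorocyclobutenone are new partners within the same reactivity pattern. No stereocentre remains, since the sp3 carbons of 16 and 18 become sp2 on aromatisation. The selectivity needed is the orientation of the [2+2] step, which the oxygen lone pair of 9 secures by making the acetal-bearing carbon the only nucleophilic site; every substituent of ring B then follows from connectivity. Slow addition of 14 keeps the ketene concentration low, which should suppress its dimerisation and the acylation of the new phenol; 9 has no β-hydrogen for a retro-ene fragmentation and no acid, base or metal is present in the hot stage, so ester, MOM ether and acetal should survive it. The o-hydroxyaryl acetal 19 is not put on silica but hydrolysed in the same flask with PPTS in wet acetone, conditions that an aryl MOM ether tolerates, to the hydrogen-bonded salicylaldehyde 20.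

Step 10
Reactants: 20 methyl 2-(4-chloro-2-formyl-3-hydroxy-5-methylphenoxy)-3-methoxy-5-(methoxymethoxy)benzoate
Product: 21 3-chloro-2-hydroxy-6-[2-methoxy-6-(methoxycarbonyl)-4-(methoxymethoxy)phenoxy]-4-methylbenzoic acid
Conditions: NaClO2, NaH2PO4, 2-methyl-2-butene (excess), t-BuOH/H2O, rt
Reagents that add atoms: sodium chlorite NaClO2, [Na+].[O-]Cl=O
Why: Pinnick oxidation: chlorous acid oxidises the hindered aldehyde to the acid, and the alkene consumes the HOCl formed before it can chlorinate ring B at C5 or ring A. The ring A phenol is still masked, so it cannot be oxidised to a quinone.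

Step 11
Reactants: 21 3-chloro-2-hydroxy-6-[2-methoxy-6-(methoxycarbonyl)-4-(methoxymethoxy)phenoxy]-4-methylbenzoic acid
Product: 22 isodihydromaldoxin, 3-chloro-2-hydroxy-6-[4-hydroxy-2-methoxy-6-(methoxycarbonyl)phenoxy]-4-methylbenzoic acid
Conditions: HCl (1.25 M in MeOH), 40 °C
Reagents that add atoms: none
Why: Acid-catalysed methanolysis of an aryl MOM ether. In methanol the ring A methyl ester can only exchange with itself, and the ring B acid, flanked by OH and the aryloxy group, should resist Fischer esterification at this temperature.

## Compound list

1 | 2-hydroxy-3-methoxybenzoic acid | COc1cccc(C(=O)O)c1O | starting material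
2 | 3-carboxy-4-hydroxy-5-methoxyphenyl hydrogen sulfate (potassium salt in the flask) | COc1cc(OS(=O)(=O)O)cc(C(=O)O)c1O | intermediate (not isolated)
3 | 2,5-dihydroxy-3-methoxybenzoic acid | COc1cc(O)cc(C(=O)O)c1O | intermediate
4 | methyl 2,5-dihydroxy-3-methoxybenzoate | COC(=O)c1cc(O)cc(OC)c1O | intermediate
5 | methyl 2-hydroxy-3-methoxy-5-(methoxymethoxy)benzoate | COC(=O)c1cc(OCOC)cc(OC)c1O | intermediate
6 | 2,2-diethoxyacetaldehyde | CCOC(C=O)OCC | starting material
7 | 1,1-dibromo-3,3-diethoxyprop-1-ene | CCOC(OCC)C=C(Br)Br | intermediate
8 | methyl 2-{[(1Z)-1-bromo-3,3-diethoxyprop-1-en-1-yl]oxy}-3-methoxy-5-(methoxymethoxy)benzoate | COC(=O)c1cc(OCOC)cc(OC)c1O/C(Br)=C/C(OCC)OCC | intermediate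
9 | methyl 2-[(3,3-diethoxyprop-1-yn-1-yl)oxy]-3-methoxy-5-(methoxymethoxy)benzoate | COC(=O)c1cc(OCOC)cc(OC)c1OC#CC(OCC)OCC | intermediate
10 | propyne | CC#C | starting material
11 | trichloroacetyl chloride | ClC(=O)C(Cl)(Cl)Cl | starting material
12 | dichloroketene | ClC(Cl)=C=O | intermediate (not isolated)
13 | 4,4-dichloro-3-methylcyclobut-2-en-1-one | O=C1C=C(C)C1(Cl)Cl | intermediate
14 | 4-chloro-3-methylcyclobut-2-en-1-one (racemic) | O=C1C=C(C)C1Cl | intermediate
15 | (3E)-4-chloro-3-methylbuta-1,3-dien-1-one | Cl/C=C(\C)C=C=O | intermediate (not isolated)
16 | methyl 2-({4-[(1E)-1-chloroprop-1-en-2-yl]-2-(diethoxymethyl)-3-oxocyclobut-1-en-1-yl}oxy)-3-methoxy-5-(methoxymethoxy)benzoate (racemic) | COC(=O)c1cc(OCOC)cc(OC)c1OC1=C(C(OCC)OCC)C(=O)C1/C(C)=C/Cl | intermediate (not isolated)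
17 | methyl 2-{[(3E,5E)-6-chloro-2-(diethoxymethyl)-5-methyl-1-oxohexa-1,3,5-trien-3-yl]oxy}-3-methoxy-5-(methoxymethoxy)benzoate | O=C=C(C(OCC)OCC)/C(Oc1c(OC)cc(OCOC)cc1C(=O)OC)=C\C(C)=C\Cl | intermediate (not isolated)
18 | methyl 2-{[4-chloro-2-(diethoxymethyl)-5-methyl-3-oxocyclohexa-1,5-dien-1-yl]oxy}-3-methoxy-5-(methoxymethoxy)benzoate (racemic) | COC(=O)c1cc(OCOC)cc(OC)c1OC1=C(C(OCC)OCC)C(=O)C(Cl)C(C)=C1 | intermediate (not isolated)
19 | methyl 2-[4-chloro-2-(diethoxymethyl)-3-hydroxy-5-methylphenoxy]-3-methoxy-5-(methoxymethoxy)benzoate | COC(=O)c1cc(OCOC)cc(OC)c1Oc1cc(C)c(Cl)c(O)c1C(OCC)OCC | intermediate (not isolated)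
20 | methyl 2-(4-chloro-2-formyl-3-hydroxy-5-methylphenoxy)-3-methoxy-5-(methoxymethoxy)benzoate | COC(=O)c1cc(OCOC)cc(OC)c1Oc1cc(C)c(Cl)c(O)c1C=O | intermediate
21 | 3-chloro-2-hydroxy-6-[2-methoxy-6-(methoxycarbonyl)-4-(methoxymethoxy)phenoxy]-4-methylbenzoic acid | COC(=O)c1cc(OCOC)cc(OC)c1Oc1cc(C)c(Cl)c(O)c1C(=O)O | intermediate
22 | isodihydromaldoxin, 3-chloro-2-hydroxy-6-[4-hydroxy-2-methoxy-6-(methoxycarbonyl)phenoxy]-4-methylbenzoic acid | COC(=O)c1cc(O)cc(OC)c1Oc1cc(C)c(Cl)c(O)c1C(=O)O | target

## Step count and least certain steps

Total: 11 steps. Longest linear sequence: 8 steps (steps 1, 2, 3, 5, 6, 9, 10, 11 from compound 1).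

**Step 9 (key step).** The cycloaddition of the ketene with 9 may be slow: the oxygen lone pair of 9 is shared with ring A, and the acetal is bulky and inductively withdrawing. Dimerisation or decomposition of the chlorovinylketene, inward rotation of chlorine on ring opening, and acylation of the new phenol by further ketene could then take over.
Fallback: the ketene is generated photochemically, not thermally. (2E)-3-Chloro-2-methylprop-2-enoic acid F1 is converted with (COCl)2 into (2E)-3-chloro-2-methylprop-2-enoyl chloride F2, and acylation of diazomethane (Et3N, Et2O, 0 °C) gives (3E)-4-chloro-1-diazo-3-methylbut-3-en-2-one F3. Irradiation of F3 in the presence of 9 (CH2Cl2, rt) triggers a Wolff rearrangement to ketene 15, whose E geometry is now fixed by F1 and which forms at a temperature at which 9 is stable. The cycloadduct 16 is then heated in toluene to reach 19, and the hydrolysis stage of step 9 follows unchanged. The detour sets out from 9 and comes back to the route at 15.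

**Step 5.** The phenol is flanked on both sides, is acidified by the ortho ester and can chelate copper, so ligand exchange and vinylation may be slow; a second substitution of the product to a ketene acetal is the competing process.
Fallback: the oxygen–carbon bond is made by base-mediated addition of the phenoxide to an alkyne, without metal catalysis. Phenol 5 and commercial 3,3-diethoxyprop-1-yne (Cs2CO3, DMSO, heat) should give the anti-Markovnikov vinyl ether methyl 2-[(3,3-diethoxyprop-1-en-1-yl)oxy]-3-methoxy-5-(methoxymethoxy)benzoate F4 as an E/Z mixture. Br2 at −78 °C gives methyl 2-(1,2-dibromo-3,3-diethoxypropoxy)-3-methoxy-5-(methoxymethoxy)benzoate F5, from which Et3N removes HBr to give methyl 2-[(2-bromo-3,3-diethoxyprop-1-en-1-yl)oxy]-3-methoxy-5-(methoxymethoxy)benzoate F6, and KN(SiMe3)2 eliminates the second HBr. The detour sets out from 5, bypasses 7, 8 and step 6, and returns at 9.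

**Step 8.** The reduction may run on to removal of both chlorines, or the intermediate may be protonated at C2 instead of C4 with allylic transposition; the monochloride is also volatile and may be lost on isolation.
Fallback: chlorine is left out of the cyclobutenone and put onto the arene afterwards. Exhaustive reduction of 13 (excess Zn, AcOH, TMEDA, EtOH, rt) gives 3-methylcyclobut-2-en-1-one F7. Benzannulation of F7 with 9 under the thermal conditions of step 9, stopped before the hydrolysis, gives methyl 2-[2-(diethoxymethyl)-3-hydroxy-5-methylphenoxy]-3-methoxy-5-(methoxymethoxy)benzoate F8, which lacks the chlorine at ring B C3. Chlorination ortho to the free hydroxyl (N-chlorosuccinimide with a thiourea catalyst that delivers chlorine ortho to a phenol) then gives 19, which is hydrolysed to 20 as in step 9. The other open position of ring B, C5, is para to the hydroxyl but shielded by CH3 and the aryloxy group, so the ortho-directing catalyst is relied on. The detour sets out from 13, uses 9, and returns at 19.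

**Step 1.** Conversion in the Elbs oxidation is typically incomplete, and further oxidation of the hydroquinone by persulfate radicals may erode the material balance.
Fallback: the C5 oxygen is introduced through a boronate. Fischer esterification of 1 gives methyl 2-hydroxy-3-methoxybenzoate F9; bromination para to the hydroxyl (Br2, AcOH) gives methyl 5-bromo-2-hydroxy-3-methoxybenzoate F10; Miyaura borylation (B2pin2, Pd(dppf)Cl2, KOAc, dioxane, 80 °C) gives methyl 2-hydroxy-3-methoxy-5-(4,4,5,5-tetramethyl-1,3,2-dioxaborolan-2-yl)benzoate F11; oxidation (NaBO3·4H2O, THF/H2O) gives the hydroquinone. The detour sets out from 1 and returns at 4.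

**Step 10.** Electrophilic chlorination of the activated ring positions by HOCl may occur if scavenging is too slow, and the hindered aldehyde, hydrogen-bonded to the ortho hydroxyl, may be oxidised slowly.
Fallback: the ring B phenol is masked before the oxidation. MOMCl and i-Pr2NEt convert 20 into methyl 2-[4-chloro-2-formyl-3-(methoxymethoxy)-5-methylphenoxy]-3-methoxy-5-(methoxymethoxy)benzoate F12, whose aldehyde is no longer hydrogen-bonded; Pinnick oxidation gives 3-chloro-6-[2-methoxy-6-(methoxycarbonyl)-4-(methoxymethoxy)phenoxy]-2-(methoxymethoxy)-4-methylbenzoic acid F13, and the conditions of step 11 remove both MOM groups. The detour sets out from 20 and returns at 22.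

## Further compounds

F1 | step 9 | (2E)-3-chloro-2-methylprop-2-enoic acid | C/C(=C\Cl)C(=O)O
F2 | step 9 | (2E)-3-chloro-2-methylprop-2-enoyl chloride | C/C(=C\Cl)C(=O)Cl
F3 | step 9 | (3E)-4-chloro-1-diazo-3-methylbut-3-en-2-one | C/C(=C\Cl)C(=O)C=[N+]=[N-]
F4 | step 5 | methyl 2-[(3,3-diethoxyprop-1-en-1-yl)oxy]-3-methoxy-5-(methoxymethoxy)benzoate (E/Z mixture) | COC(=O)c1cc(OCOC)cc(OC)c1OC=CC(OCC)OCC
F5 | step 5 | methyl 2-(1,2-dibromo-3,3-diethoxypropoxy)-3-methoxy-5-(methoxymethoxy)benzoate (diastereomer mixture) | COC(=O)c1cc(OCOC)cc(OC)c1OC(Br)C(Br)C(OCC)OCC
F6 | step 5 | methyl 2-[(2-bromo-3,3-diethoxyprop-1-en-1-yl)oxy]-3-methoxy-5-(methoxymethoxy)benzoate (E/Z mixture) | COC(=O)c1cc(OCOC)cc(OC)c1OC=C(Br)C(OCC)OCC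
F7 | step 8 | 3-methylcyclobut-2-en-1-one | CC1=CC(=O)C1
F8 | step 8 | methyl 2-[2-(diethoxymethyl)-3-hydroxy-5-methylphenoxy]-3-methoxy-5-(methoxymethoxy)benzoate | COC(=O)c1cc(OCOC)cc(OC)c1Oc1cc(C)cc(O)c1C(OCC)OCC
F9 | step 1 | methyl 2-hydroxy-3-methoxybenzoate | COC(=O)c1cccc(OC)c1O
F10 | step 1 | methyl 5-bromo-2-hydroxy-3-methoxybenzoate | COC(=O)c1cc(Br)cc(OC)c1O
F11 | step 1 | methyl 2-hydroxy-3-methoxy-5-(4,4,5,5-tetramethyl-1,3,2-dioxaborolan-2-yl)benzoate | COC(=O)c1cc(B2OC(C)(C)C(C)(C)O2)cc(OC)c1O
F12 | step 10 | methyl 2-[4-chloro-2-formyl-3-(methoxymethoxy)-5-methylphenoxy]-3-methoxy-5-(methoxymethoxy)benzoate | COC(=O)c1cc(OCOC)cc(OC)c1Oc1cc(C)c(Cl)c(OCOC)c1C=O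
F13 | step 10 | 3-chloro-6-[2-methoxy-6-(methoxycarbonyl)-4-(methoxymethoxy)phenoxy]-2-(methoxymethoxy)-4-methylbenzoic acid | COC(=O)c1cc(OCOC)cc(OC)c1Oc1cc(C)c(Cl)c(OCOC)c1C(=O)O
A1 | alternative 1 | benzyl 4-[4-(benzyloxy)-2-methoxy-6-(methoxycarbonyl)phenoxy]-6-methyl-2-oxo-2H-pyran-3-carboxylate | COC(=O)c1cc(OCc2ccccc2)cc(OC)c1OC1=C(C(=O)OCc2ccccc2)C(=O)OC(C)=C1
A2 | alternative 1 | 2-chloro-1,1-diethoxyethene | CCOC(=CCl)OCC
A3 | alternative 1 | benzyl 6-[4-(benzyloxy)-2-methoxy-6-(methoxycarbonyl)phenoxy]-3-chloro-2-ethoxy-4-methylbenzoate | COC(=O)c1cc(OCc2ccccc2)cc(OC)c1Oc1cc(C)c(Cl)c(OCC)c1C(=O)OCc1ccccc1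
A4 | alternative 2 | tert-butyl 3-chloro-6-(3-methoxy-2,3-dioxopropoxy)-2-(methoxymethoxy)-4-methylbenzoate | COC(=O)C(=O)COc1cc(C)c(Cl)c(OCOC)c1C(=O)OC(C)(C)C
A5 | alternative 2 | 4,4-dimethoxybut-3-en-2-one | CC(=O)C=C(OC)OC
A6 | alternative 2 | tert-butyl 3-chloro-6-[4-hydroxy-2-methoxy-6-(methoxycarbonyl)phenoxy]-2-(methoxymethoxy)-4-methylbenzoate | COC(=O)c1cc(O)cc(OC)c1Oc1cc(C)c(Cl)c(OCOC)c1C(=O)OC(C)(C)C
A7 | alternative 3 | 4-chloro-3-(methoxymethoxy)-5-methyl-2-(trimethylsilyl)phenyl trifluoromethanesulfonate | COCOc1c(Cl)c(C)cc(OS(=O)(=O)C(F)(F)F)c1[Si](C)(C)C
A8 | alternative 3 | 4-chloro-3-(methoxymethoxy)-5-methylbenzyne | COCOC1=C(Cl)C(C)=CC#C1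
A9 | alternative 3 | carbon dioxide | O=C=O
A10 | alternative 3 | 3-chloro-6-[2-methoxy-6-(methoxycarbonyl)-4-(methoxymethoxy)phenoxy]-2-(methoxymethoxy)-4-methylbenzoic acid | COC(=O)c1cc(OCOC)cc(OC)c1Oc1cc(C)c(Cl)c(OCOC)c1C(=O)O
A11 | alternative 3 | 2-chloro-5-methoxy-1,7-bis(methoxymethoxy)-3-methyl-9H-xanthen-9-one | O=C1c2cc(OCOC)cc(OC)c2Oc2cc(C)c(Cl)c(OCOC)c21
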